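The readings were computed on assumed constants.

The reading comes at 80 min, and the dispute is whether that is late enough for this flask to use up its incoming ligand.

| flask | starting complex | incoming ligand | scavenger | remark | time |
|---|---|---|---|---|---|
| Monday's | 0.14 M | 0.10 M | 0.15 M | run made earlier |  |
| Thursday's | 0.22 M | 0.10 M | 0.15 M | run made earlier |  |
| Sunday's | 0.10 M | 0.20 M | 0.15 M | run made earlier |  |
| flask | 0.10 M | 0.100 M | 0.150 M |  | 80 min |

| run | time / min | complex with one exchanged / % | complex with two exchanged / % |
|---|---|---|---|
| Monday's | 6.00 | 19.0 | 1.9 |
| Monday's | 15.0 | 31.7 | 4.0 |
| Monday's | 30.0 | 40.2 | 8.2 |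
| Monday's | 50.0 | 43.6 | 10.1 |
| Thursday's | 6.00 | 17.8 | 0.5 |
| Thursday's | 15.0 | 27.4 | 3.3 |
| Thursday's | 30.0 | 32.2 | 5.5 |
| Thursday's | 50.0 | 33.9 | 5.0 |
| Sunday's | 6.00 | 32.3 | 4.2 |
| Sunday's | 15.0 | 46.6 | 15.5 |
| Sunday's | 30.0 | 47.6 | 32.3 |
| Sunday's | 50.0 | 40.9 | 48.2 |

(standard deviation of a reading: 0.5 percentage points)

- equivalents of incoming ligand to starting complex, everything else as given, that leave most complex with one exchanged at 80 min
- the amount of complex with one exchanged then, in percent of the starting complex charged
- the amount of complex with one exchanged with the amounts as given



Call uptake the ligand found in the products per starting complex charged: one-exchanged plus two times two-exchanged. Take each complex to have two like sites.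

The counter argues from the charge. If chance spreads the uptake, one-exchanged is two times the fraction of sites taken times the fraction free. Monday's last reading has uptake 0.638 equiv, for which chance gives 43.4%, and 43.6% was read. That curve tops at one equivalent of uptake, the crossing where one-exchanged is used as fast as it is made, and Sunday's readings flatten between uptakes 0.776 and 1.12. This flask holds 1.00 equiv, so the counter expects the limiting reagent to be consumed and the flask to stand on the crossing, at half.

The clock answers that ligand thins out. Define the site constant as the rate of ligand use divided by ligand and by free sites, where free sites per complex are two minus uptake. Sunday's ligand equals its free sites, so the reciprocal of free sites grows straight with time. Its slope, divided by the complex charged, gives 0.213 M⁻¹ min⁻¹, and the earlier reading gives 0.211 M⁻¹ min⁻¹.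

In this flask, free sites over ligand start at two and grow by the factor 5.50 by the reading. My reckoning therefore gives uptake 0.900 equiv, less than the charge, and a share of 49.5%. Reaching the crossing on time takes a larger charge, found by trial, since the exponent of the factor carries two minus the equivalents: the factor above asks for 1.10 equiv, the smaller factor at that charge asks for 1.12 equiv, and the next round gives 1.13 equiv.

The forecast sided with the clock but set the share lower than I do, at 47.5%, with 48% at 1.12 equiv: “A small excess, about 1.1 equiv, reaches the peak at 80 min”.

The flask gives 50.3%, and 50.5% at 1.08 equiv. Its uptake is 0.918 equiv, with 8.20% of the ligand left and one-exchanged still made 1.25 times as fast as used, so the clock wins. The counter's region is late: at 800 min the site constant gives uptake 1.00 equiv, and the flask holds 0% of its ligand and 50.9% one-exchanged.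

    starting complex + incoming ligand → leaving ligand + complex with one exchanged (k = 0.510 M⁻¹ min⁻¹)
    complex with one exchanged + incoming ligand → leaving ligand + complex with two exchanged (k = 0.230 M⁻¹ min⁻¹)
    leaving ligand + starting complex ⇌ idle adduct, settled at all times (K = 70.0 M⁻¹)
    scavenger + leaving ligand → scavenged by-product (k = 13.0 M⁻¹ min⁻¹)
    starting complex → decomposition product (k = 2.10 × 10⁻⁵ min⁻¹)

A like flask with 0.060 M of ligand holds 0.600 equiv, below the crossing. The site constant gives uptake 0.560 equiv and a share of 40.3%; the computed flask gives 41.5%.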